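Follow the partner through this flask: ask first where each partner molecule must end, then whether the time allows it.

substrate 0.021 M; partner 1.20 equiv (fed, over 2.0 h); protic impurity 0.0105 M; time 8.0 d

    substrate → intermediate (k1 = 0.23 h⁻¹)
    partner + intermediate → product (k2 = 14 M⁻¹ h⁻¹)
    partner + protic impurity → quenched reagent (k3 = 31 M⁻¹ h⁻¹)

- the reaction counts as stopped when no species that holds the substrate changes by six tenths of a point or more over the second half of the time
- run time (flask): 8.0 d

- why nothing more happens at 8.0 d, or that something still does (it is still moving / forward and back rates have come level / all of the substrate has reacted)
- product at 8.0 d, in percent of the substrate charged
- intermediate at 8.0 d, in percent of the substrate charged

We build the flask up by hand. With the first step by itself, the substrate has a half-life of 0.13 d, far shorter than the 8.0 d allowed, so at the end intermediate stands in its place.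

Now add the partner. Each product costs one partner, and the half-life of intermediate by the second step, with the whole partner charge counted at once, is 0.082 d, also shorter than the run. With 1.20 equiv of partner the substrate is the limiting reagent, and our reckoning stands at 100% product.

Now add the protic impurity, which also costs one partner per molecule. Its selectivity factor over the intermediate is 2.21, and it is present from the start, while the intermediate must first form. We therefore reckon as if it takes its whole charge, which leaves 70.0% of the substrate charged: this is the free partner, the partner charged less the impurity charged, as a percentage of the substrate charged. The partner is now limiting, so in this flask we commit to product 70.0% and intermediate 30.0%, with the substrate fully reacted. Any impurity that survives in this flask leaves one partner more for the intermediate, so we expect its product at or above the free partner.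

The forecast says all of the substrate has reacted, with product 71% (69% to 73%) and intermediate 29% (27% to 31%), the impurity acting “with its larger rate constant and early access to the partner”. Its product stands 1 percentage point above ours.

At 8.0 d the flask shows all of the substrate has reacted, with product 70.6% and intermediate 29.4%.

The flask's product lies 0.60 points above the free partner, and its impurity left over, 1.25% of its own charge, equals 0.626% of the substrate charged. In the neighbouring flask with 3.00 equiv of partner, the free partner is 250%, above the substrate charge. The substrate is limiting again, so we reckon product 100% and spare partner 50.0% of its own charge. That neighbour gives product 100%, intermediate 0%, and 50% of its partner charge remaining.

The numbers were drawn at random within sensible limits; the flask was simulated.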